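Atom labels: chromone rings A and C, 3',5'-dimethoxyphenyl ring B; side chain C7 (benzylic carbinol), C8 (carries the ether oxygen to C4'), C9 (CH2OH).
Cuts, in retrosynthetic order: the three phenolic O–benzyl bonds and the C9 ester level; the C7–H bond (back to an aryl ketone); the C8–O4' ether bond; C8–C9 in the chain fragment; O1–C2 and then C2–C3 of ring C.
Forward: rings A and B are bought. An aldol condensation makes C2–C3, oxidative cyclization closes ring C at O1–C2, and carbenoid O–H insertion attaches the three-carbon chain to O4'. Ketone reduction, ester reduction and debenzylation follow.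
Enabling feature: C8 sits between C7 and C9 and bears the oxygen to C4' of ring B. Once C7 is a ketone and C9 an ester, C8–H is a doubly activated acidic proton and C8 racemizes freely, so a racemate can be drained into one stereoisomer.
Stereochemistry: C7 and C8 are both fixed in that one reduction (transfer hydrogenation with dynamic kinetic resolution, (S,S)-TsDPEN ligand on ruthenium). No later step breaks a bond at either center.

Key step: step 9

Assumption: the sense of induction is taken from the aryl ketone model of the TsDPEN catalysts (the (S,S) ligand gives the spatial arrangement of (S)-1-phenylethanol, here labelled 7R because C8 outranks the arene), and syn selectivity is taken from the behaviour of alpha-alkoxy beta-keto esters.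

Step 1
Reactants: 1 phloroacetophenone (2,4,6-trihydroxyacetophenone)
Product: 2 dibenzyl phloroacetophenone (2-hydroxy-4,6-bis(benzyloxy)acetophenone)
Conditions: BnBr (2.1 equiv), K2CO3 (2.2 equiv), DMF, rt
Reagents that add atoms: benzyl bromide, BrCc1ccccc1
Why: Williamson etherification in which the 4-OH and one of the two equivalent ortho OH groups are alkylated, after which the last OH is tied up in a hydrogen bond to the acetyl carbonyl and is too poor a nucleophile for the limited amount of benzyl bromide.

Step 2
Reactants: 3 syringaldehyde (4-hydroxy-3,5-dimethoxybenzaldehyde)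
Product: 4 O-allylsyringaldehyde (4-(allyloxy)-3,5-dimethoxybenzaldehyde)
Conditions: allyl bromide (1.3 equiv), K2CO3 (1.5 equiv), DMF, 60 °C
Reagents that add atoms: allyl bromide, C=CCBr
Why: Williamson etherification of an acidic para-formyl phenol with a small, very reactive halide, giving an ether that survives hydroxide and can later be removed without touching benzyl ethers.

Step 3
Reactants: 2 dibenzyl phloroacetophenone; 4 O-allylsyringaldehyde
Product: 5 chalcone (E)-3-[4-(allyloxy)-3,5-dimethoxyphenyl]-1-[2,4-bis(benzyloxy)-6-hydroxyphenyl]prop-2-en-1-one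
Conditions: KOH (10 equiv), EtOH/THF, rt; then 1 M HCl
Reagents that add atoms: none
Why: Claisen–Schmidt condensation in which the acetophenone enolate adds to the non-enolizable aldehyde and E1cB loss of water gives the conjugated E-alkene (the future C2–C3 bond), all ethers being inert to hydroxide.

Step 4
Reactants: 5 chalcone
Product: 7 allyl dibenzyl tricin (2-[4-(allyloxy)-3,5-dimethoxyphenyl]-5,7-bis(benzyloxy)-4H-chromen-4-one), via flavanone 6 (not isolated)
Conditions: I2 (10 mol %), DMSO, 120 °C
Reagents that add atoms: none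
Why: Iodine/DMSO oxidative cyclization of a 2'-hydroxychalcone, in which 6-endo oxa-Michael addition of the free phenol forms O1–C2 (flavanone 6), iodination at C3 and loss of HI aromatize ring C, and DMSO reoxidizes HI to I2; any allyl ether cleaved on the way gives phenol 8, the product of the next step.

Step 5
Reactants: 7 allyl dibenzyl tricin
Product: 8 dibenzyltricin (5,7-bis(benzyloxy)-2-(4-hydroxy-3,5-dimethoxyphenyl)-4H-chromen-4-one)
Conditions: Pd(PPh3)4 (5 mol %), morpholine (5 equiv), THF, rt
Reagents that add atoms: none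
Why: Tsuji–Trost type deallylation in which zerovalent palladium ionizes the allyl aryl ether, the stabilized phenoxide leaves and morpholine takes up the allyl fragment irreversibly, while benzyl ethers, methyl ethers and the flavone are untouched.

Step 6
Reactants: 9 benzyloxyacetophenone (4'-(benzyloxy)acetophenone); 10 diethyl carbonate
Product: 11 keto ester ethyl 3-[4-(benzyloxy)phenyl]-3-oxopropanoate
Conditions: NaH (2.5 equiv), 10 (3 equiv), THF, reflux; then cold 1 M HCl
Reagents that add atoms: none
Why: Crossed Claisen condensation in which the ketone enolate is acylated by the non-enolizable carbonate (C8–C9 bond) and deprotonation of the product by the second equivalent of base drives the equilibrium.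

Step 7
Reactants: 11 keto ester
Product: 12 diazo keto ester ethyl 3-[4-(benzyloxy)phenyl]-2-diazo-3-oxopropanoate
Conditions: 4-acetamidobenzenesulfonyl azide (1.1 equiv), Et3N (1.5 equiv), MeCN, 0 °C to rt
Reagents that add atoms: 4-acetamidobenzenesulfonyl azide, CC(=O)Nc1ccc(cc1)S(=O)(=O)N=[N+]=[N-]
Why: Regitz diazo transfer in which the amine-generated enolate of the 1,3-dicarbonyl attacks the terminal nitrogen of the sulfonyl azide and fragmentation leaves N2 on carbon with loss of the sulfonamide.

Step 8
Reactants: 8 dibenzyltricin; 12 diazo keto ester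
Product: 13 racemic keto ester ethyl 3-[4-(benzyloxy)phenyl]-2-{4-[5,7-bis(benzyloxy)-4-oxo-4H-chromen-2-yl]-2,6-dimethoxyphenoxy}-3-oxopropanoate
Conditions: Rh2(OAc)4 (2 mol %), ClCH2CH2Cl, 80 °C, slow addition of 12 (1.5 equiv)
Reagents that add atoms: none
Why: Rhodium carbenoid O–H insertion, well known for phenols and 2-diazo-1,3-dicarbonyl compounds, in which Rh2(OAc)4 (divalent rhodium) expels N2, the strongly electrophilic carbene carbon is captured by the only O–H group present and a proton shift completes the C8–O4' bond, so the hindered phenoxide never has to act as an SN2 nucleophile; C8 is deliberately formed racemic.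

Step 9
Reactants: 13 racemic keto ester
Product: 15 syn hydroxy ester ethyl (2S,3R)-3-[4-(benzyloxy)phenyl]-2-{4-[5,7-bis(benzyloxy)-4-oxo-4H-chromen-2-yl]-2,6-dimethoxyphenoxy}-3-hydroxypropanoate, via enol 14 (not isolated)
Conditions: RuCl(p-cymene)[(S,S)-TsDPEN] (2 mol %), HCO2H/Et3N 5:2, CH2Cl2, 30 °C
Reagents that add atoms: none
Why: Triethylamine in the HCO2H/Et3N medium interconverts the two enantiomers of 13 through enol 14 faster than either is reduced, while the ruthenium hydride (divalent ruthenium) formed from the catalyst and formate hands its Ru–H to C7 and its N–H to the carbonyl oxygen in a concerted outer-sphere six-membered transition state, which creates the C7–H bond. The reaction type is the Noyori–Ikariya asymmetric transfer hydrogenation with dynamic kinetic resolution, known for alpha-alkoxy and alpha-aryloxy beta-keto esters, which gives syn monoprotected 1,2-diols. No ring is closed or opened. C7 is controlled by the (S,S)-TsDPEN ligand, since the CH/pi contact between the p-cymene ligand and the electron-rich 4-benzyloxyphenyl group exposes the ketone face that leads to the 3R (later 7R) carbinol. C8 is controlled by which enantiomer reacts faster, namely the one that can place its C8–OAr bond anti to the incoming hydride in a polar Felkin–Anh arrangement, so the whole racemate should drain into the syn (threo) 2S,3R isomer. The step needs syn selectivity, face selectivity and chemoselectivity for the C7 ketone; the acidity of C8–H (flanked by ketone, ester and aryloxy group) keeps racemization fast enough for the first two, and the vinylogous ester character of the C4 carbonyl of ring C, further enriched by the 5- and 7-alkoxy groups, keeps the flavone and the ester out of reach of the hydride.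

Step 10
Reactants: 15 syn hydroxy ester
Product: 17 tri-O-benzyl threo diol 5,7-bis(benzyloxy)-2-[4-({(1R,2R)-1-[4-(benzyloxy)phenyl]-1,3-dihydroxypropan-2-yl}oxy)-3,5-dimethoxyphenyl]-4H-chromen-4-one, via hydroxy aldehyde 16 (not isolated)
Conditions: NaBH4 (6 equiv), THF/EtOH 2:1, 0 °C to rt; then H2O
Reagents that add atoms: none
Why: Borohydride reduction of an ester activated by its alpha-aryloxy and beta-hydroxy groups, standard for beta-O-4 type hydroxy esters, which passes through aldehyde 16, spares the flavone (flavones do not react with NaBH4 at room temperature) and breaks no bond at C7 or C8, the change from 2S to 8R being only a change of CIP priority.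

Step 11
Reactants: 17 tri-O-benzyl threo diol
Product: 18 tricin 4'-O-[threo-beta-(4-hydroxyphenyl)glyceryl] ether (7R,8R)
Conditions: H2 (1 atm), 10% Pd/C, EtOAc/THF 1:1, rt, stopped when debenzylation is complete
Reagents that add atoms: none
Why: Catalytic hydrogenolysis of aryl benzyl ethers, which under neutral conditions at 1 atm should cleave the three O–CH2Ph bonds much faster than it attacks the secondary benzylic C7–OH bond or the C2=C3 bond of ring C, leaving C7 and C8 unchanged.

Compound list
1 | phloroacetophenone (2,4,6-trihydroxyacetophenone) | CC(=O)c1c(O)cc(O)cc1O | starting material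
2 | 2-hydroxy-4,6-bis(benzyloxy)acetophenone | CC(=O)c1c(O)cc(OCc2ccccc2)cc1OCc1ccccc1 | intermediate
3 | syringaldehyde (4-hydroxy-3,5-dimethoxybenzaldehyde) | COc1cc(C=O)cc(OC)c1O | starting material
4 | 4-(allyloxy)-3,5-dimethoxybenzaldehyde | COc1cc(C=O)cc(OC)c1OCC=C | intermediate
5 | (E)-3-[4-(allyloxy)-3,5-dimethoxyphenyl]-1-[2,4-bis(benzyloxy)-6-hydroxyphenyl]prop-2-en-1-one | COc1cc(/C=C/C(=O)c2c(O)cc(OCc3ccccc3)cc2OCc2ccccc2)cc(OC)c1OCC=C | intermediate
6 | racemic 2-[4-(allyloxy)-3,5-dimethoxyphenyl]-5,7-bis(benzyloxy)chroman-4-one (flavanone, not isolated) | COc1cc(C2CC(=O)c3c(OCc4ccccc4)cc(OCc4ccccc4)cc3O2)cc(OC)c1OCC=C | intermediate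
7 | 2-[4-(allyloxy)-3,5-dimethoxyphenyl]-5,7-bis(benzyloxy)-4H-chromen-4-one (4'-O-allyl-5,7-di-O-benzyltricin) | COc1cc(-c2cc(=O)c3c(OCc4ccccc4)cc(OCc4ccccc4)cc3o2)cc(OC)c1OCC=C | intermediate
8 | 5,7-bis(benzyloxy)-2-(4-hydroxy-3,5-dimethoxyphenyl)-4H-chromen-4-one (5,7-di-O-benzyltricin) | COc1cc(-c2cc(=O)c3c(OCc4ccccc4)cc(OCc4ccccc4)cc3o2)cc(OC)c1O | intermediate
9 | 4'-(benzyloxy)acetophenone | CC(=O)c1ccc(OCc2ccccc2)cc1 | starting material
10 | diethyl carbonate | CCOC(=O)OCC | starting material
11 | ethyl 3-[4-(benzyloxy)phenyl]-3-oxopropanoate | CCOC(=O)CC(=O)c1ccc(OCc2ccccc2)cc1 | intermediate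
12 | ethyl 3-[4-(benzyloxy)phenyl]-2-diazo-3-oxopropanoate | CCOC(=O)C(=[N+]=[N-])C(=O)c1ccc(OCc2ccccc2)cc1 | intermediate
13 | racemic ethyl 3-[4-(benzyloxy)phenyl]-2-{4-[5,7-bis(benzyloxy)-4-oxo-4H-chromen-2-yl]-2,6-dimethoxyphenoxy}-3-oxopropanoate | COc1cc(-c2cc(=O)c3c(OCc4ccccc4)cc(OCc4ccccc4)cc3o2)cc(OC)c1OC(C(=O)OCC)C(=O)c1ccc(OCc2ccccc2)cc1 | intermediate
14 | (E)-enol tautomer of 13, OH hydrogen-bonded to the ester carbonyl (not isolated) | COc1cc(-c2cc(=O)c3c(OCc4ccccc4)cc(OCc4ccccc4)cc3o2)cc(OC)c1O/C(C(=O)OCC)=C(/O)c1ccc(OCc2ccccc2)cc1 | intermediate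
15 | ethyl (2S,3R)-3-[4-(benzyloxy)phenyl]-2-{4-[5,7-bis(benzyloxy)-4-oxo-4H-chromen-2-yl]-2,6-dimethoxyphenoxy}-3-hydroxypropanoate (syn, threo) | COc1cc(-c2cc(=O)c3c(OCc4ccccc4)cc(OCc4ccccc4)cc3o2)cc(OC)c1O[C@H](C(=O)OCC)[C@H](O)c1ccc(OCc2ccccc2)cc1 | intermediate
16 | (2S,3R)-3-[4-(benzyloxy)phenyl]-2-{4-[5,7-bis(benzyloxy)-4-oxo-4H-chromen-2-yl]-2,6-dimethoxyphenoxy}-3-hydroxypropanal (not isolated) | COc1cc(-c2cc(=O)c3c(OCc4ccccc4)cc(OCc4ccccc4)cc3o2)cc(OC)c1O[C@H](C=O)[C@H](O)c1ccc(OCc2ccccc2)cc1 | intermediate
17 | 5,7-bis(benzyloxy)-2-[4-({(1R,2R)-1-[4-(benzyloxy)phenyl]-1,3-dihydroxypropan-2-yl}oxy)-3,5-dimethoxyphenyl]-4H-chromen-4-one (7R,8R, threo) | COc1cc(-c2cc(=O)c3c(OCc4ccccc4)cc(OCc4ccccc4)cc3o2)cc(OC)c1O[C@H](CO)[C@H](O)c1ccc(OCc2ccccc2)cc1 | intermediate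
18 | 5,7-dihydroxy-2-[4-({(1R,2R)-1,3-dihydroxy-1-(4-hydroxyphenyl)propan-2-yl}oxy)-3,5-dimethoxyphenyl]-4H-chromen-4-one, tricin 4'-O-[threo-beta-(4-hydroxyphenyl)glyceryl] ether (7R,8R) | COc1cc(-c2cc(=O)c3c(O)cc(O)cc3o2)cc(OC)c1O[C@H](CO)[C@H](O)c1ccc(O)cc1 | target

Total step count: 11. Longest linear sequence: 8 steps (step 1 or step 2, then steps 3, 4, 5, 8, 9, 10, 11).

Steps most likely to fail

Step 9. Hydride transfer to the crowded, electron-rich C7 ketone may be too slow. The discrimination between the two equilibrating enantiomers may also be too weak, which would erode syn or facial selectivity. The fallback is an auxiliary-controlled Evans syn glycolate aldol, which builds the C7–C8 bond instead of the C7–H bond. It sets out from phenol 8, which is alkylated with commercial (S)-4-benzyl-3-(chloroacetyl)oxazolidin-2-one (K2CO3, catalytic KI, DMF, rt). This gives the aryloxyacetyl imide (S)-4-benzyl-3-({4-[5,7-bis(benzyloxy)-4-oxo-4H-chromen-2-yl]-2,6-dimethoxyphenoxy}acetyl)oxazolidin-2-one F1. The imide is enolized with Bu2BOTf and i-Pr2NEt in CH2Cl2, with one extra equivalent of the boron triflate to saturate the flavone carbonyl. Addition of commercial 4-(benzyloxy)benzaldehyde at −78 °C should then give, through the Zimmerman–Traxler chair of the Z-boron enolate, the (2S,3R) syn aldol imide F2. NaBH4 in THF/H2O removes the auxiliary reductively and the sequence comes back to the route at diol 17.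

Step 8. Capture of the carbene by the hindered, doubly hydrogen-bonded phenol may be outrun by carbene dimerization, Wolff rearrangement or attack on the flavone carbonyl oxygen. The fallback replaces carbene chemistry with polar substitution. It sets out from keto ester 11, which is chlorinated at C2 with N-chlorosuccinimide in CH2Cl2 to give racemic ethyl 3-[4-(benzyloxy)phenyl]-2-chloro-3-oxopropanoate F3. Displacement of chloride by the potassium phenoxide of 8 (K2CO3, DMF, rt to 50 °C) is the classical entry to 2-aryloxy-1,3-dicarbonyl compounds and comes back to the route at keto ester 13.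

Step 4. At 120 °C iodine and the HI it releases may strip the allyl group unevenly, add to its double bond or cleave the peri 5-O-benzyl ether, so that mixtures result. The fallback is a Baker–Venkataraman construction of ring C, which needs no oxidant. It sets out from aldehyde 4 and acetophenone 2.
- Pinnick oxidation of 4 (NaClO2, NaH2PO4, 2-methyl-2-butene, t-BuOH/H2O) gives 4-(allyloxy)-3,5-dimethoxybenzoic acid F4.
- Steglich esterification with the phenol of 2 (EDC, DMAP, CH2Cl2) gives 2-acetyl-3,5-bis(benzyloxy)phenyl 4-(allyloxy)-3,5-dimethoxybenzoate F5.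
- KOH in pyridine at 50 °C shifts the aroyl group from oxygen to the acetyl carbon, giving 1-[4-(allyloxy)-3,5-dimethoxyphenyl]-3-[2,4-bis(benzyloxy)-6-hydroxyphenyl]propane-1,3-dione F6.
- Cyclodehydration (NaOAc, AcOH, 100 °C) closes O1–C2 and comes back to the route at flavone 7.

Further compounds
F1 | step 9 | (S)-4-benzyl-3-({4-[5,7-bis(benzyloxy)-4-oxo-4H-chromen-2-yl]-2,6-dimethoxyphenoxy}acetyl)oxazolidin-2-one | COc1cc(-c2cc(=O)c3c(OCc4ccccc4)cc(OCc4ccccc4)cc3o2)cc(OC)c1OCC(=O)N1[C@@H](Cc2ccccc2)COC1=O
F2 | step 9 | (S)-4-benzyl-3-[(2S,3R)-3-[4-(benzyloxy)phenyl]-2-{4-[5,7-bis(benzyloxy)-4-oxo-4H-chromen-2-yl]-2,6-dimethoxyphenoxy}-3-hydroxypropanoyl]oxazolidin-2-one | COc1cc(-c2cc(=O)c3c(OCc4ccccc4)cc(OCc4ccccc4)cc3o2)cc(OC)c1O[C@H](C(=O)N1[C@@H](Cc2ccccc2)COC1=O)[C@H](O)c1ccc(OCc2ccccc2)cc1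
F3 | step 8 | racemic ethyl 3-[4-(benzyloxy)phenyl]-2-chloro-3-oxopropanoate | CCOC(=O)C(Cl)C(=O)c1ccc(OCc2ccccc2)cc1
F4 | step 4 | 4-(allyloxy)-3,5-dimethoxybenzoic acid | COc1cc(C(=O)O)cc(OC)c1OCC=C
F5 | step 4 | 2-acetyl-3,5-bis(benzyloxy)phenyl 4-(allyloxy)-3,5-dimethoxybenzoate | CC(=O)c1c(OC(=O)c2cc(OC)c(OCC=C)c(OC)c2)cc(OCc2ccccc2)cc1OCc1ccccc1
F6 | step 4 | 1-[4-(allyloxy)-3,5-dimethoxyphenyl]-3-[2,4-bis(benzyloxy)-6-hydroxyphenyl]propane-1,3-dione | COc1cc(C(=O)CC(=O)c2c(O)cc(OCc3ccccc3)cc2OCc2ccccc2)cc(OC)c1OCC=C
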